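I had no rate constants for this flask, so I looked for an amount that the earlier runs could give me in their place.

| flask | solid substrate | solid reagent | remark | time |
|---|---|---|---|---|
| maple | 0.70 M | 0.75 M | run made earlier |  |
| cedar | 1.1 M | 0.75 M | run made earlier |  |
| birch | 0.50 M | 1.1 M | run made earlier |  |
| flask | 0.50 M | 0.750 M |  | 30 min |

- maple (time / min: product / %): 2.50: 2.3; 4.00: 6.0; 6.00: 11.3; 10.0: 23.6; 20.0: 55.3; 30.0: 72.9
- cedar (time / min: product / %): 2.50: 2.0; 4.00: 3.4; 6.00: 8.3; 10.0: 15.5; 20.0: 34.6; 30.0: 46.0
- birch (time / min: product / %): 2.50: 2.8; 8.00: 24.6; 15.0: 54.5; 20.0: 76.2; 30.0: 95.6

(each reading ± 1 percentage point)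

- given per volume of solution although it is solid: solid substrate, solid reagent
- the numbers in the tables scatter by 1 percentage point (one standard deviation)
- at the start none of the solid substrate is in solution
- at the start none of the solid reagent is in solution

- ochre: doubling the dissolution coefficient of the solid substrate, all else as stated
- blue: doubling the solubility of the solid substrate, all else as stated
- violet: doubling the dissolution coefficient of the solid reagent, all else as stated
- grey: doubling the solubility of the solid reagent, all else as stated

1. product at 30 min, in percent of the solid substrate charged
2. the change that raises the amount of product at 30 min, in percent of the solid substrate charged most ("none" if none brings more than 2 percentage points) (ochre / blue / violet / grey / none)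
3. amount of product at 30 min, in percent of the solid substrate charged, after blue

Maple has the flask's solid reagent, 0.75 M, and more solid substrate, 0.70 M against 0.50 M. At 30.0 min maple held 0.510 M of product and cedar, with 1.1 M of solid substrate, 0.506 M, so the extra substrate bought no product that the scatter can show. Their mean is 0.508 M. I call it the reagent cap C: the product that this charge of solid reagent gave by that time with solid substrate in surplus.

Maple stood at 72.9% at 30.0 min because its charge stands above C, which makes solid reagent its limiting reagent. The flask's charge stands just below C: C is 102% of it, but C was read with substrate in surplus, so it does not tell me whether the flask reaches full conversion. My reckoning ends at that estimate and gives no point value.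

The forecast went further: 91% (87% to 94%), with blue best at 96%, on the ground that “charges barely matter early”.

The flask gave 93.5%, which is 0.468 M of product, below C; blue was best, at 97.3%.

    solid substrate ⇌ dissolved substrate, rate k1*(cs1 - [dissolved substrate]) while solid is left; crystals form when [dissolved substrate] > cs1 (solubility = 0.190 M, k = 0.00577 s⁻¹)
    dissolved substrate + partner → product (k = 0.0328 L mol⁻¹ s⁻¹)
    solid reagent ⇌ partner, rate k3*(cs3 - [partner]) while solid is left; crystals form when [partner] > cs3 (solubility = 0.410 M, k = 0.00165 s⁻¹)
    partner → decomposed reagent (k = 0.00190 s⁻¹)

In the flask the partner, dissolved reagent, had a half-life of 6.1 min by its decomposition at 11.3 min, shorter than the 11.3 min by which half of the solid reagent's dissolution up to the asked time was done. By 30.0 min, 0.257 M stood as decomposed reagent beside 0.468 M of product.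

For a neighbouring flask, the same flask with 2.0 M of solid substrate, C gives 25.4% of the charge; the computed flask gave 25.4%.

The runs were generated by integration with constants of no real substance, and the scatter is random.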